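With the target numbered as a bicyclo[3.2.1]oct-2-en-8-one (allyl-bearing bridgehead C1, enol ether C2=C3, acetoxy carbon C4, methoxy-bearing bridgehead C5, aryl carbon C6, methyl carbon C7, carbonyl bridge C8), the C5–C8 bond is kept for a late transannular aldol. The seven-membered ring C1–C7, which carries every substituent, then becomes the real problem, with C8 as an ester on C1. One operation, rhodium-carbenoid cyclopropanation of a trioxygenated diene followed by Cope rearrangement of the cis-divinylcyclopropane, forms C1–C2 and C5–C6, closes that ring and sets C6 under catalyst control. Its precursors are a (3,4,5-trimethoxystyryl)diazoacetate and (Z)-1,3-dimethoxy-2-silyloxybutadiene.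

Key step: step 7

Remark 1: the atom numbers C1–C8 of the target are used for all intermediates, whatever the locants in their systematic names.
Remark 2 (assumption): Rh2(R-DOSP)4, dirhodium tetrakis[(R)-N-(4-dodecylphenylsulfonyl)prolinate], is taken to give cyclopropane 13 as the (1R,2R) isomer by analogy with its usual sense of induction with styryldiazoacetates; this sense is to be confirmed on the first batch, and Rh2(S-DOSP)4 would replace it with no other change if the antipode formed.
Remark 3 (assumption): the C8 carbinol configuration of 20 is of no consequence because it is oxidised in step 13; the epimer with the hydroxyl over the C2–C4 bridge is written.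

Step 1
Reactants: 1 3,4,5-trimethoxybenzaldehyde; 2 (2-carboxyethyl)triphenylphosphonium bromide
Product: 4 (E)-4-(3,4,5-trimethoxyphenyl)but-3-enoic acid, via phosphonium ylide carboxylate 3 (not isolated)
Conditions: NaN(SiMe3)2 (2.1 equiv), THF, −78 °C → rt; aq. HCl work-up
Reagents that add atoms: none
Why: Wittig olefination of an aryl aldehyde with the doubly deprotonated salt; the carboxylate in the ylide chain should favour the (E)-alkene, which stays in the β,γ-position because it is conjugated with the arene.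

Step 2
Reactants: 4 (E)-4-(3,4,5-trimethoxyphenyl)but-3-enoic acid
Product: 5 methyl (E)-4-(3,4,5-trimethoxyphenyl)but-3-enoate
Conditions: MeOH, H2SO4 (cat.), 50 °C
Reagents that add atoms: methanol, CO
Why: Fischer esterification; the styrenyl double bond has no driving force to move into conjugation with the ester under these conditions.

Step 3
Reactants: 5 methyl (E)-4-(3,4,5-trimethoxyphenyl)but-3-enoate
Product: 6 methyl (E)-2-diazo-4-(3,4,5-trimethoxyphenyl)but-3-enoate
Conditions: 4-acetamidobenzenesulfonyl azide, DBU, MeCN, 0 °C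
Reagents that add atoms: 4-acetamidobenzenesulfonyl azide, CC(=O)Nc1ccc(cc1)S(=O)(=O)N=[N+]=[N-]
Why: Regitz diazo transfer to the methylene that is activated by both the ester and the styrenyl group; the product is used promptly because vinyldiazoacetates slowly cyclise to pyrazoles.

Step 4
Reactants: 7 methyl methoxyacetate
Product: 8 N,2-dimethoxy-N-methylacetamide
Conditions: MeNH(OMe)·HCl, i-PrMgCl, THF, −20 → 0 °C
Reagents that add atoms: N,O-dimethylhydroxylamine hydrochloride, CNOC.Cl
Why: Weinreb amide formation by aminolysis of the ester with the chloromagnesium amide generated in the flask.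

Step 5
Reactants: 9 methyl vinyl ether; 8 N,2-dimethoxy-N-methylacetamide
Product: 11 1,3-dimethoxybut-3-en-2-one, via 1-methoxyvinyllithium 10 (not isolated)
Conditions: t-BuLi, THF, −78 → 0 °C; then 8, −78 °C; aq. NH4Cl
Reagents that add atoms: none
Why: α-Lithiation of the vinyl ether and Weinreb ketone synthesis; the chelated tetrahedral adduct prevents a second addition and the neutral quench keeps the enol ether intact.

Step 6
Reactants: 11 1,3-dimethoxybut-3-en-2-one
Product: 12 (Z)-tert-butyl[(1,3-dimethoxybuta-1,3-dien-2-yl)oxy]dimethylsilane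
Conditions: TBSOTf, Et3N, CH2Cl2, −78 → 0 °C
Reagents that add atoms: tert-butyldimethylsilyl trifluoromethanesulfonate, CC(C)(C)[Si](C)(C)OS(=O)(=O)C(F)(F)F
Why: Soft enolisation and O-silylation at the only enolisable carbon; the (Z)-enol ether (methoxy cis to silyloxy) is expected because the (E)-isomer would suffer allylic strain between the methoxy group and the 1-methoxyvinyl residue.

Step 7
Reactants: 6 methyl (E)-2-diazo-4-(3,4,5-trimethoxyphenyl)but-3-enoate; 12 (Z)-tert-butyl[(1,3-dimethoxybuta-1,3-dien-2-yl)oxy]dimethylsilane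
Product: 14 methyl (3R,4S)-5-[(tert-butyldimethylsilyl)oxy]-4,6-dimethoxy-3-(3,4,5-trimethoxyphenyl)cyclohepta-1,5-diene-1-carboxylate, via cis-divinylcyclopropane 13 (not isolated)
Conditions: Rh2(R-DOSP)4 (1 mol %), 12 (2 equiv), hexanes/toluene, −40 °C, slow addition of 6; then rt → 50 °C
Reagents that add atoms: none
Why: The catalyst turns 6 into a donor/acceptor carbenoid whose carbenoid carbon cyclopropanates the CH2=C(OMe) end of 12 with the dienyl residue cis to the styryl group, which forms C1–C2 and gives 13, and 13 then undergoes Cope rearrangement on warming. This is the established tandem cyclopropanation/Cope (formal 4+3) reaction of vinyldiazoacetates with alkoxy- and silyloxy-dienes. The seven-membered ring closes by a concerted suprafacial [3,3] shift through a boat transition state, in which C5–C6 forms while the cyclopropane bond between C1 and C3 breaks. C6 is controlled by the catalyst, which fixes the absolute configuration of 13 that the boat geometry relays, and C5 follows from the (E)-styryl and (Z)-methoxyvinyl termini, which place aryl and methoxy cis. The step needs attack at the disubstituted enol ether instead of the trisubstituted silyl enol ether, and at the carbenoid carbon instead of the vinylogous position; the steric demand of the carbenoid, the aryl-capped vinyl terminus and the hydrocarbon solvent should secure both.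

Step 8
Reactants: 14 methyl (3R,4S)-5-[(tert-butyldimethylsilyl)oxy]-4,6-dimethoxy-3-(3,4,5-trimethoxyphenyl)cyclohepta-1,5-diene-1-carboxylate
Product: 16 methyl (1R,5S,6R,7S)-4-[(tert-butyldimethylsilyl)oxy]-3,5-dimethoxy-7-methyl-1-(prop-2-en-1-yl)-6-(3,4,5-trimethoxyphenyl)cyclohept-3-ene-1-carboxylate, via lithium ester enolate 15 (not isolated)
Conditions: Me2CuLi (from MeLi and CuBr·SMe2), Et2O, −40 → 0 °C; then allyl bromide, DMPU, THF, −40 °C → rt
Reagents that add atoms: methyllithium, C[Li] (delivered as lithium dimethylcuprate, [Li+].C[Cu-]C); allyl bromide, C=CCBr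
Why: Tandem cuprate 1,4-addition and enolate alkylation; methyl should add to C7 on the face opposite the C6 aryl and C5 methoxy groups, and enolate 15, whose new methyl is held pseudo-axial by allylic strain, should take up allyl on the other face, so that allyl and methyl are trans.

Step 9
Reactants: 16 methyl (1R,5S,6R,7S)-4-[(tert-butyldimethylsilyl)oxy]-3,5-dimethoxy-7-methyl-1-(prop-2-en-1-yl)-6-(3,4,5-trimethoxyphenyl)cyclohept-3-ene-1-carboxylate
Product: 17 [(1R,5S,6R,7S)-4-[(tert-butyldimethylsilyl)oxy]-3,5-dimethoxy-7-methyl-1-(prop-2-en-1-yl)-6-(3,4,5-trimethoxyphenyl)cyclohept-3-en-1-yl]methanol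
Conditions: LiAlH4, Et2O, 0 °C; Na2SO4·10H2O quench
Reagents that add atoms: none
Why: Hydride reduction of the hindered ester to the neopentyl alcohol; the silyl enol ether is inert to LiAlH4 and the non-acidic quench avoids its hydrolysis.

Step 10
Reactants: 17 [(1R,5S,6R,7S)-4-[(tert-butyldimethylsilyl)oxy]-3,5-dimethoxy-7-methyl-1-(prop-2-en-1-yl)-6-(3,4,5-trimethoxyphenyl)cyclohept-3-en-1-yl]methanol
Product: 18 (1R,5S,6R,7S)-4-[(tert-butyldimethylsilyl)oxy]-3,5-dimethoxy-7-methyl-1-(prop-2-en-1-yl)-6-(3,4,5-trimethoxyphenyl)cyclohept-3-ene-1-carbaldehyde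
Conditions: (n-Pr)4N[RuO4] (5 mol %), N-methylmorpholine N-oxide, 4 Å molecular sieves, CH2Cl2, rt
Reagents that add atoms: none
Why: Ley–Griffith oxidation under neutral conditions, which spare the electron-rich silyl enol ether; the aldehyde has no α-hydrogen and cannot epimerise or over-oxidise under these conditions.

Step 11
Reactants: 18 (1R,5S,6R,7S)-4-[(tert-butyldimethylsilyl)oxy]-3,5-dimethoxy-7-methyl-1-(prop-2-en-1-yl)-6-(3,4,5-trimethoxyphenyl)cyclohept-3-ene-1-carbaldehyde
Product: 19 (1S,5S,6R,7S)-3,5-dimethoxy-7-methyl-4-oxo-1-(prop-2-en-1-yl)-6-(3,4,5-trimethoxyphenyl)cyclohept-2-ene-1-carbaldehyde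
Conditions: Pd(OAc)2 (1.2 equiv), MeCN, rt → 40 °C
Reagents that add atoms: none
Why: Saegusa–Ito oxidation; the palladium enolate formed at C3 has β-hydrogens only at C2, so elimination can give only the C2=C3–C4(=O) enone.

Step 12
Reactants: 19 (1S,5S,6R,7S)-3,5-dimethoxy-7-methyl-4-oxo-1-(prop-2-en-1-yl)-6-(3,4,5-trimethoxyphenyl)cyclohept-2-ene-1-carbaldehyde
Product: 20 (1S,5R,6R,7S,8R)-8-hydroxy-3,5-dimethoxy-7-methyl-1-(prop-2-en-1-yl)-6-(3,4,5-trimethoxyphenyl)bicyclo[3.2.1]oct-2-en-4-one
Conditions: DBU (0.5 equiv), THF, 0 °C → rt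
Reagents that add atoms: none
Why: Transannular aldol addition; C5–H is the only enolisable position, and the formyl carbon on C1 can bond to C5 only as a one-carbon bridge syn to the C7 methyl and anti to the C6 aryl, which fixes C5, while dehydration is impossible because both neighbours of C8 are quaternary.

Step 13
Reactants: 20 (1S,5R,6R,7S,8R)-8-hydroxy-3,5-dimethoxy-7-methyl-1-(prop-2-en-1-yl)-6-(3,4,5-trimethoxyphenyl)bicyclo[3.2.1]oct-2-en-4-one
Product: 21 (1S,5R,6R,7S)-3,5-dimethoxy-7-methyl-1-(prop-2-en-1-yl)-6-(3,4,5-trimethoxyphenyl)bicyclo[3.2.1]oct-2-ene-4,8-dione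
Conditions: Dess–Martin periodinane, NaHCO3, CH2Cl2, rt
Reagents that add atoms: none
Why: Dess–Martin oxidation of a hindered secondary alcohol under buffered, non-basic conditions, which avoid retro-aldol opening; the dione cannot enolise between the carbonyls.

Step 14
Reactants: 21 (1S,5R,6R,7S)-3,5-dimethoxy-7-methyl-1-(prop-2-en-1-yl)-6-(3,4,5-trimethoxyphenyl)bicyclo[3.2.1]oct-2-ene-4,8-dione
Product: 22 (1S,4R,5S,6R,7S)-4-hydroxy-3,5-dimethoxy-7-methyl-1-(prop-2-en-1-yl)-6-(3,4,5-trimethoxyphenyl)bicyclo[3.2.1]oct-2-en-8-one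
Conditions: NaBH4 (1.0 equiv), CeCl3·7H2O, MeOH, −78 °C
Reagents that add atoms: none
Why: Luche reduction; with CeCl3 in methanol the conjugated C4 carbonyl should be reduced 1,2 in preference to the isolated C8 ketone, which is flanked by two quaternary carbons, and hydride should arrive on the face of C4 syn to the C8 bridge because the endo C6 aryl covers the other face, giving the (4R)-alcohol.

Step 15
Reactants: 22 (1S,4R,5S,6R,7S)-4-hydroxy-3,5-dimethoxy-7-methyl-1-(prop-2-en-1-yl)-6-(3,4,5-trimethoxyphenyl)bicyclo[3.2.1]oct-2-en-8-one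
Product: 23 (1S,4R,5S,6R,7S)-3,5-dimethoxy-7-methyl-8-oxo-1-(prop-2-en-1-yl)-6-(3,4,5-trimethoxyphenyl)bicyclo[3.2.1]oct-2-en-4-yl acetate
Conditions: Ac2O, pyridine, DMAP (cat.), CH2Cl2, 0 °C → rt
Reagents that add atoms: acetic anhydride, CC(=O)OC(C)=O
Why: Nucleophile-catalysed acetylation of the secondary allylic alcohol under mild base, which should not trigger retro-aldol cleavage of the β-hydroxy ketone.

Compound list
1 | 3,4,5-trimethoxybenzaldehyde | COc1cc(C=O)cc(OC)c1OC | starting material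
2 | (2-carboxyethyl)triphenylphosphonium bromide | OC(=O)CC[P+](c1ccccc1)(c1ccccc1)c1ccccc1.[Br-] | starting material
3 | sodium 3-(triphenyl-λ5-phosphanylidene)propanoate (ylide carboxylate) | [Na+].[O-]C(=O)CC=P(c1ccccc1)(c1ccccc1)c1ccccc1 | intermediate
4 | (E)-4-(3,4,5-trimethoxyphenyl)but-3-enoic acid | OC(=O)C/C=C/c1cc(OC)c(OC)c(OC)c1 | intermediate
5 | methyl (E)-4-(3,4,5-trimethoxyphenyl)but-3-enoate | COC(=O)C/C=C/c1cc(OC)c(OC)c(OC)c1 | intermediate
6 | methyl (E)-2-diazo-4-(3,4,5-trimethoxyphenyl)but-3-enoate | COC(=O)C(=[N+]=[N-])/C=C/c1cc(OC)c(OC)c(OC)c1 | intermediate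
7 | methyl methoxyacetate | COCC(=O)OC | starting material
8 | N,2-dimethoxy-N-methylacetamide | COCC(=O)N(C)OC | intermediate
9 | methyl vinyl ether | COC=C | starting material
10 | 1-methoxyvinyllithium | [Li]C(=C)OC | intermediate
11 | 1,3-dimethoxybut-3-en-2-one | COCC(=O)C(=C)OC | intermediate
12 | (Z)-tert-butyl[(1,3-dimethoxybuta-1,3-dien-2-yl)oxy]dimethylsilane | CO/C=C(\O[Si](C)(C)C(C)(C)C)C(=C)OC | intermediate
13 | methyl (1R,2R)-2-{(Z)-1-[(tert-butyldimethylsilyl)oxy]-2-methoxyethenyl}-2-methoxy-1-[(E)-2-(3,4,5-trimethoxyphenyl)ethenyl]cyclopropane-1-carboxylate (the two alkenyl groups cis) | COC(=O)[C@@]1(/C=C/c2cc(OC)c(OC)c(OC)c2)C[C@]1(OC)/C(O[Si](C)(C)C(C)(C)C)=C/OC | intermediate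
14 | methyl (3R,4S)-5-[(tert-butyldimethylsilyl)oxy]-4,6-dimethoxy-3-(3,4,5-trimethoxyphenyl)cyclohepta-1,5-diene-1-carboxylate (aryl and methoxy cis) | COC(=O)C1=C[C@H](c2cc(OC)c(OC)c(OC)c2)[C@H](OC)C(O[Si](C)(C)C(C)(C)C)=C(OC)C1 | intermediate
15 | lithium ester enolate of the C7-methylated ester (exocyclic C1=C(OMe)OLi; 5S,6R,7S) | [Li+].COC([O-])=C1CC(OC)=C(O[Si](C)(C)C(C)(C)C)[C@@H](OC)[C@@H](c2cc(OC)c(OC)c(OC)c2)[C@@H]1C | intermediate
16 | methyl (1R,5S,6R,7S)-4-[(tert-butyldimethylsilyl)oxy]-3,5-dimethoxy-7-methyl-1-(prop-2-en-1-yl)-6-(3,4,5-trimethoxyphenyl)cyclohept-3-ene-1-carboxylate | C=CC[C@@]1(C(=O)OC)CC(OC)=C(O[Si](C)(C)C(C)(C)C)[C@@H](OC)[C@@H](c2cc(OC)c(OC)c(OC)c2)[C@@H]1C | intermediate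
17 | [(1R,5S,6R,7S)-4-[(tert-butyldimethylsilyl)oxy]-3,5-dimethoxy-7-methyl-1-(prop-2-en-1-yl)-6-(3,4,5-trimethoxyphenyl)cyclohept-3-en-1-yl]methanol | C=CC[C@@]1(CO)CC(OC)=C(O[Si](C)(C)C(C)(C)C)[C@@H](OC)[C@@H](c2cc(OC)c(OC)c(OC)c2)[C@@H]1C | intermediate
18 | (1R,5S,6R,7S)-4-[(tert-butyldimethylsilyl)oxy]-3,5-dimethoxy-7-methyl-1-(prop-2-en-1-yl)-6-(3,4,5-trimethoxyphenyl)cyclohept-3-ene-1-carbaldehyde | C=CC[C@@]1(C=O)CC(OC)=C(O[Si](C)(C)C(C)(C)C)[C@@H](OC)[C@@H](c2cc(OC)c(OC)c(OC)c2)[C@@H]1C | intermediate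
19 | (1S,5S,6R,7S)-3,5-dimethoxy-7-methyl-4-oxo-1-(prop-2-en-1-yl)-6-(3,4,5-trimethoxyphenyl)cyclohept-2-ene-1-carbaldehyde | C=CC[C@@]1(C=O)C=C(OC)C(=O)[C@@H](OC)[C@@H](c2cc(OC)c(OC)c(OC)c2)[C@@H]1C | intermediate
20 | (1S,5R,6R,7S,8R)-8-hydroxy-3,5-dimethoxy-7-methyl-1-(prop-2-en-1-yl)-6-(3,4,5-trimethoxyphenyl)bicyclo[3.2.1]oct-2-en-4-one | C=CC[C@]12C=C(OC)C(=O)[C@](OC)([C@@H]1O)[C@@H](c1cc(OC)c(OC)c(OC)c1)[C@@H]2C | intermediate
21 | (1S,5R,6R,7S)-3,5-dimethoxy-7-methyl-1-(prop-2-en-1-yl)-6-(3,4,5-trimethoxyphenyl)bicyclo[3.2.1]oct-2-ene-4,8-dione | C=CC[C@]12C=C(OC)C(=O)[C@](OC)(C1=O)[C@@H](c1cc(OC)c(OC)c(OC)c1)[C@@H]2C | intermediate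
22 | (1S,4R,5S,6R,7S)-4-hydroxy-3,5-dimethoxy-7-methyl-1-(prop-2-en-1-yl)-6-(3,4,5-trimethoxyphenyl)bicyclo[3.2.1]oct-2-en-8-one | C=CC[C@]12C=C(OC)[C@@H](O)[C@](OC)(C1=O)[C@@H](c1cc(OC)c(OC)c(OC)c1)[C@@H]2C | intermediate
23 | (1S,4R,5S,6R,7S)-3,5-dimethoxy-7-methyl-8-oxo-1-(prop-2-en-1-yl)-6-(3,4,5-trimethoxyphenyl)bicyclo[3.2.1]oct-2-en-4-yl acetate (CNP0181407.1) | C=CC[C@]12C=C(OC)[C@@H](OC(C)=O)[C@](OC)(C1=O)[C@@H](c1cc(OC)c(OC)c(OC)c1)[C@@H]2C | target

Total step count: 15.
Longest linear sequence: 12 steps (steps 1–3, then 7–15); the diene arm (steps 4–6, then 7–15) is of equal length.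

Steps most likely to fail

Step 7. Enantiocontrol may be eroded if the alkoxy-substituted donor–acceptor cyclopropane opens to a zwitterion before it rearranges, and the carbenoid may partly react at its vinylogous terminus. The fallback moves stereocontrol from the catalyst to a covalently bound auxiliary and allows purification of diastereomers. It sets out from acid 4, which would be esterified with (R)-pantolactone (DCC, DMAP, CH2Cl2) to give the pantolactonyl butenoate F1. Diazo transfer as in step 3 would give the pantolactonyl vinyldiazoacetate F2. Reaction of F2 with 12 under the achiral catalyst Rh2(O2CC7H15)4 in hexanes would pass through the pantolactonyl cis-divinylcyclopropane F3 to the pantolactonyl cycloheptadiene ester F4, which would be freed from its minor diastereomer by chromatography or crystallisation. Brief methanolysis (NaOMe, MeOH, 0 °C) would then return the route at 14. The enantiomer of the auxiliary would be chosen by the same first-batch check as in remark 2.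

Step 8. The cuprate may add incompletely to the hindered, γ-branched enoate, and the copper-bound enolate may be protonated on work-up instead of being allylated. The fallback uncouples the two bond formations and sets out from 14. Silyl-accelerated conjugate addition (Me2CuLi, Me3SiCl, THF, −78 °C) would give the O-methyl O-trimethylsilyl ketene acetal F5, which aqueous NH4Cl would hydrolyse to the C7-methylated saturated ester F6 as a mixture at C1. Deprotonation of F6 with LiN(i-Pr)2 in THF/DMPU at −78 °C would regenerate the free lithium enolate 15, and allyl bromide would be added under the same allylic-strain control. The fallback returns at 16.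

Step 14. Hydride may also attack the strained C8 bridging ketone, or methoxide may open the non-enolisable 1,3-dione by retro-Claisen cleavage. The fallback changes the order of events so that C4 is reduced while C8 is still a carbinol, and it sets out from 20. Hydroxyl-directed reduction (Me4NBH(OAc)3, MeCN/AcOH, −20 °C), with internal hydride delivery from the C8 oxygen to the upper face of C4, would give the 4,8-diol F7. Acetylation without DMAP (Ac2O, pyridine, 0 °C) should occur at the allylic C4 hydroxyl and spare the C8 hydroxyl, which lies between two quaternary carbons, to give the 8-hydroxy 4-acetate F8. Dess–Martin oxidation of F8 would return the route at 23.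

Further compounds
F1 | step 7 | (3R)-4,4-dimethyl-2-oxooxolan-3-yl (E)-4-(3,4,5-trimethoxyphenyl)but-3-enoate | CC1(C)COC(=O)[C@@H]1OC(=O)C/C=C/c1cc(OC)c(OC)c(OC)c1
F2 | step 7 | (3R)-4,4-dimethyl-2-oxooxolan-3-yl (E)-2-diazo-4-(3,4,5-trimethoxyphenyl)but-3-enoate | CC1(C)COC(=O)[C@@H]1OC(=O)C(=[N+]=[N-])/C=C/c1cc(OC)c(OC)c(OC)c1
F3 | step 7 | (3R)-4,4-dimethyl-2-oxooxolan-3-yl (1R,2R)-2-{(Z)-1-[(tert-butyldimethylsilyl)oxy]-2-methoxyethenyl}-2-methoxy-1-[(E)-2-(3,4,5-trimethoxyphenyl)ethenyl]cyclopropane-1-carboxylate | CC1(C)COC(=O)[C@@H]1OC(=O)[C@@]2(/C=C/c3cc(OC)c(OC)c(OC)c3)C[C@]2(OC)/C(O[Si](C)(C)C(C)(C)C)=C/OC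
F4 | step 7 | (3R)-4,4-dimethyl-2-oxooxolan-3-yl (3R,4S)-5-[(tert-butyldimethylsilyl)oxy]-4,6-dimethoxy-3-(3,4,5-trimethoxyphenyl)cyclohepta-1,5-diene-1-carboxylate | CC1(C)COC(=O)[C@@H]1OC(=O)C2=C[C@H](c3cc(OC)c(OC)c(OC)c3)[C@H](OC)C(O[Si](C)(C)C(C)(C)C)=C(OC)C2
F5 | step 8 | O-methyl O-trimethylsilyl ketene acetal of ester F6 (exocyclic C1=C; 5S,6R,7S) | COC(O[Si](C)(C)C)=C1CC(OC)=C(O[Si](C)(C)C(C)(C)C)[C@@H](OC)[C@@H](c2cc(OC)c(OC)c(OC)c2)[C@@H]1C
F6 | step 8 | methyl (5S,6R,7S)-4-[(tert-butyldimethylsilyl)oxy]-3,5-dimethoxy-7-methyl-6-(3,4,5-trimethoxyphenyl)cyclohept-3-ene-1-carboxylate (C1 not defined) | COC(=O)C1CC(OC)=C(O[Si](C)(C)C(C)(C)C)[C@@H](OC)[C@@H](c2cc(OC)c(OC)c(OC)c2)[C@@H]1C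
F7 | step 14 | (1S,4R,5R,6R,7S,8R)-3,5-dimethoxy-7-methyl-1-(prop-2-en-1-yl)-6-(3,4,5-trimethoxyphenyl)bicyclo[3.2.1]oct-2-ene-4,8-diol | C=CC[C@]12C=C(OC)[C@@H](O)[C@](OC)([C@@H]1O)[C@@H](c1cc(OC)c(OC)c(OC)c1)[C@@H]2C
F8 | step 14 | (1S,4R,5R,6R,7S,8R)-8-hydroxy-3,5-dimethoxy-7-methyl-1-(prop-2-en-1-yl)-6-(3,4,5-trimethoxyphenyl)bicyclo[3.2.1]oct-2-en-4-yl acetate | C=CC[C@]12C=C(OC)[C@@H](OC(C)=O)[C@](OC)([C@@H]1O)[C@@H](c1cc(OC)c(OC)c(OC)c1)[C@@H]2C
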